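The C5 ketone beside the C4 tertiary carbinol in the 14-membered carbocycle is read as a hydrated C5≡C6 triple bond, and the ring is cut there. One ring-closing alkyne metathesis of an acyclic diyne, carrying prop-1-ynyl groups on C4 and C7, makes the C5≡C6 bond and the macrocycle at once, without touching the C8=C9 olefin, the acrylate on C1, the C12–C13 oxirane or any stereocentre; the freed C4 hydroxyl then directs tin, and so oxygen, to C5. In the diyne, C1, C12 and C13 come from (R)-carvone oxide, C4 from (R)-2-methylglycidol, and the C6–C10 enyne arm is joined at C11 through an allyl sulfone.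

Key step: step 30

Remark on numbering: C1 carries the acrylate (C15; C16 is its carboxyl carbon, C17 its methylene); the ring continues C2, C3, C4 (carbinol), C5 (ketone), C6, C7, C8=C9, C10, C11, C12–C13 (oxirane), C14. Open-chain intermediates keep these numbers.
Remark on mixtures: 5, 14 and 31 are assumed to be carried as epimer mixtures at centres that are erased later (carbinol carbon of 5, sulfonyl carbons C2 of 14 and C10 of 31); their SMILES leave these centres open.
Abbreviations: PMP = 4-methoxyphenyl, PMB = 4-methoxybenzyl, TES = triethylsilyl.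

Step 1
Reactants: 1 (R)-carvone
Product: 2 trans-carvone oxide
Conditions: 30% H2O2, NaOH (cat.), MeOH, 0 °C
Reagents that add atoms: hydrogen peroxide, OO
Why: Weitz–Scheffer epoxidation: hydroperoxide adds to the enone β-carbon anti to the isopropenyl group and closes the oxirane, which sets both oxirane centres (later C12 and C13) relative to the carvone centre (later C1), while the unactivated isopropenyl olefin should not react.

Step 2
Reactants: 2 trans-carvone oxide
Product: 3 allylic chloride (2-(chloromethyl)allyl group on the ring)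
Conditions: Ca(OCl)2, solid CO2, CH2Cl2/H2O, 0 °C
Reagents that add atoms: calcium hypochlorite, [Ca+2].[O-]Cl.[O-]Cl
Why: Ene-type allylic chlorination by HOCl made in the flask: chlorine adds to the terminal carbon of the isopropenyl group and a methyl proton is lost, which oxygenates the later C16 position in masked form without touching a stereocentre.

Step 3
Reactants: 3 allylic chloride
Product: 4 PMP ether
Conditions: 4-methoxyphenol, K2CO3, NaI (cat.), DMF, 25 °C
Reagents that add atoms: 4-methoxyphenol, COc1ccc(O)cc1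
Why: Williamson ether synthesis: the weakly basic phenoxide displaces the primary allylic chloride (SN2 and SN2′ give the same ether) and should leave the epoxy ketone alone.

Step 4
Reactants: 4 PMP ether
Product: 5 α-hydroxy ketone (OH on the ketone CH2 carbon, later C2; epimer mixture)
Conditions: NaN(SiMe3)2, THF, −78 °C; 2-(phenylsulfonyl)-3-phenyloxaziridine; aq. NH4Cl
Reagents that add atoms: 2-(phenylsulfonyl)-3-phenyloxaziridine, O=S(=O)(N1OC1c1ccccc1)c1ccccc1
Why: Davis α-hydroxylation: the ketone can enolise only toward its CH2 group and the sodium enolate takes oxygen from the oxaziridine; the new carbinol centre needs no control because step 5 cleaves it.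

Step 5
Reactants: 5 α-hydroxy ketone
Product: 7 seco hydroxy ester (C2 CH2OH; C11 CO2Me), via seco aldehyde ester 6 (not isolated)
Conditions: Pb(OAc)4, MeOH/PhMe, 0 °C; filtration; NaBH4, MeOH, −20 °C
Reagents that add atoms: methanol, CO
Why: Criegee-type cleavage of the α-ketol through its methanol hemiketal gives the C11 methyl ester and the C2 aldehyde, which NaBH4 reduces at once (chemoselective over the glycidic ester) before the C1 centre next to the aldehyde can epimerise.

Step 6
Reactants: 7 seco hydroxy ester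
Product: 8 C2 iodide
Conditions: I2, PPh3, imidazole, CH2Cl2, 0 °C
Reagents that add atoms: iodine, II
Why: Appel-type iodination (Garegg–Samuelsson conditions): the oxyphosphonium salt of the primary alcohol is displaced by iodide in an SN2 step at C2, away from all stereocentres.

Step 7
Reactants: 8 C2 iodide
Product: 9 C2 phenyl sulfone (C11 methyl ester)
Conditions: PhSO2Na, DMF, 60 °C
Reagents that add atoms: sodium benzenesulfinate, [Na+].[O-]S(=O)c1ccccc1
Why: SN2 S-alkylation of the sulfinate by the primary iodide installs the carbanion-stabilising group at C2 without any oxidant or thiolate that could attack the oxirane.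

Step 8
Reactants: 9 C2 phenyl sulfone
Product: 10 C11 epoxy alcohol
Conditions: i-Bu2AlH, CH2Cl2, −78 °C; Rochelle salt
Reagents that add atoms: none
Why: Hydride reduction of the glycidic ester to the primary alcohol at −78 °C, where sulfone and oxirane are inert; the ester must go before a C2 carbanion is made, since that carbanion would otherwise be acylated intramolecularly.

Step 9
Reactants: 10 C11 epoxy alcohol
Product: 11 C11 TES ether
Conditions: Et3SiCl, imidazole, CH2Cl2, 0 °C
Reagents that add atoms: chlorotriethylsilane, CC[Si](Cl)(CC)CC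
Why: Standard silylation of the primary alcohol removes the only acidic proton before the carbanion chemistry of step 11.

Step 10
Reactants: 12 (R)-2-methylglycidol
Product: 13 (S)-2-{[(4-methoxybenzyl)oxy]methyl}-2-methyloxirane
Conditions: NaH, 4-methoxybenzyl chloride, Bu4NI (cat.), THF/DMF, 0 °C
Reagents that add atoms: 4-methoxybenzyl chloride, COc1ccc(CCl)cc1
Why: Williamson etherification at the primary oxygen; no bond to the quaternary centre is broken, so the configuration is kept and only the descriptor changes through the priority rules.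

Step 11
Reactants: 11 C11 TES ether; 13 (S)-2-{[(4-methoxybenzyl)oxy]methyl}-2-methyloxirane
Product: 14 coupled hydroxy sulfone (C4 tertiary OH; C5 O-PMB; C2 epimers)
Conditions: n-BuLi, THF, −78 °C; BF3·OEt2; 13; −78 °C; aq. NH4Cl
Reagents that add atoms: none
Why: The α-sulfonyl carbanion opens the BF3-activated 2,2-disubstituted epoxide at its CH2 terminus (SN2, forming C2–C3), so the C4 carbinol centre comes unchanged from 13, and the epimeric sulfonyl carbon is erased in step 12.

Step 12
Reactants: 14 coupled hydroxy sulfone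
Product: 15 C4 tertiary alcohol (C2 now CH2)
Conditions: Na(Hg), Na2HPO4, MeOH/THF, −20 °C
Reagents that add atoms: none
Why: Reductive desulfonylation by electron transfer from sodium amalgam cleaves the C2–S bond and protonates C2; ethers, silyl ether and oxirane should not accept electrons under these buffered conditions.

Step 13
Reactants: 15 C4 tertiary alcohol
Product: 16 C4/C11 bis-TES ether
Conditions: Et3SiOTf, 2,6-lutidine, CH2Cl2, −78 to 0 °C
Reagents that add atoms: triethylsilyl trifluoromethanesulfonate, CC[Si](CC)(CC)OS(=O)(=O)C(F)(F)F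
Why: The silyl triflate silylates the hindered tertiary hydroxyl and installs the protecting group that the metathesis catalyst later requires.

Step 14
Reactants: 16 C4/C11 bis-TES ether
Product: 17 C5 primary alcohol
Conditions: DDQ, CH2Cl2/pH 7 buffer, 0 °C
Reagents that add atoms: none
Why: Oxidative PMB cleavage by benzylic hydride abstraction; the PMP aryl ether has no benzylic C–H and the buffer protects the TES ethers.

Step 15
Reactants: 17 C5 primary alcohol
Product: 18 C5 aldehyde
Conditions: Dess–Martin periodinane, NaHCO3, CH2Cl2, 0 °C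
Reagents that add atoms: none
Why: Dess–Martin oxidation of the neopentyl-type primary alcohol; the aldehyde has no α-hydrogen, so C4 cannot epimerise.

Step 16
Reactants: 18 C5 aldehyde
Product: 19 1,1-dibromoalkene
Conditions: CBr4, PPh3, Et3N, CH2Cl2, 0 °C
Reagents that add atoms: tetrabromomethane, BrC(Br)(Br)Br
Why: Ramirez olefination (first stage of the Corey–Fuchs sequence) with the dibromomethylene ylide, buffered by Et3N for the silyl ethers.

Step 17
Reactants: 19 1,1-dibromoalkene
Product: 21 C4 prop-1-ynyl compound, via lithium acetylide 20 (not isolated)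
Conditions: n-BuLi (2.1 equiv), THF, −78 °C; MeI, −78 to 20 °C
Reagents that add atoms: iodomethane, CI
Why: Second stage of the Corey–Fuchs reaction: bromine–lithium exchange, Fritsch–Buttenberg–Wiechell rearrangement and deprotonation give the acetylide, which is C-methylated to the capped alkyne.

Step 18
Reactants: 21 C4 prop-1-ynyl compound
Product: 22 C11 alcohol (C4 O-TES kept)
Conditions: PPTS (cat.), MeOH/CH2Cl2, 0 °C
Reagents that add atoms: none
Why: Acid-catalysed methanolysis should remove the unhindered primary TES ether far faster than the tertiary one at the crowded C4.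

Step 19
Reactants: 23 prenyl acetate
Product: 24 (E)-4-hydroxy-3-methylbut-2-en-1-yl acetate
Conditions: SeO2 (0.3 equiv), t-BuOOH, CH2Cl2, 20 °C
Reagents that add atoms: tert-butyl hydroperoxide, CC(C)(C)OO (oxygen relayed by selenium dioxide, O=[Se]=O)
Why: Riley allylic oxidation (ene reaction, then [2,3]-sigmatropic shift) hydroxylates the (E)-methyl group of the trisubstituted olefin, which fixes the E geometry of the later C8=C9 bond.

Step 20
Reactants: 24 (E)-4-hydroxy-3-methylbut-2-en-1-yl acetate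
Product: 25 (E)-4-bromo-3-methylbut-2-en-1-yl acetate
Conditions: CBr4, PPh3, CH2Cl2, 0 °C
Reagents that add atoms: tetrabromomethane, BrC(Br)(Br)Br
Why: Appel bromination of the primary allylic alcohol by SN2 displacement, without allylic transposition.

Step 21
Reactants: 25 (E)-4-bromo-3-methylbut-2-en-1-yl acetate
Product: 27 (E)-3-methylhept-2-en-5-yn-1-ol, via enyne acetate 26 (not isolated)
Conditions: CH3C≡CMgBr, CuI (cat.), THF, −40 to 0 °C; K2CO3 (cat.), MeOH, 20 °C
Reagents that add atoms: prop-1-ynylmagnesium bromide, CC#C[Mg]Br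
Why: Copper-catalysed coupling of the alkynyl Grignard reagent with the primary allylic bromide at its CH2 carbon gives the skipped enyne with the olefin geometry kept, and methanolysis of the acetate then frees the alcohol.

Step 22
Reactants: 27 (E)-3-methylhept-2-en-5-yn-1-ol
Product: 28 (E)-1-bromo-3-methylhept-2-en-5-yne
Conditions: CBr4, PPh3, CH2Cl2, 0 °C
Reagents that add atoms: tetrabromomethane, BrC(Br)(Br)Br
Why: Appel bromination of the primary allylic alcohol under neutral conditions that spare the skipped enyne.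

Step 23
Reactants: 28 (E)-1-bromo-3-methylhept-2-en-5-yne
Product: 29 (E)-3-methylhept-2-en-5-yn-1-yl phenyl sulfone
Conditions: PhSO2Na, DMF, 20 °C
Reagents that add atoms: sodium benzenesulfinate, [Na+].[O-]S(=O)c1ccccc1
Why: SN2 S-alkylation of the sulfinate; the acidic allyl sulfone is made only after the Grignard step, so it never meets a basic organometallic.

Step 24
Reactants: 22 C11 alcohol; 29 (E)-3-methylhept-2-en-5-yn-1-yl phenyl sulfone
Product: 31 acyclic diyne C10 sulfone (C10 epimers), via triflate 30 (not isolated)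
Conditions: 22, Tf2O, 2,6-lutidine, CH2Cl2, −78 °C; 29, n-BuLi, THF, −78 °C; then 30, −78 to −40 °C
Reagents that add atoms: none
Why: α-Alkylation of the lithiated allyl sulfone by the primary epoxy triflate (SN2 at C11) forms C10–C11; allyl sulfone anions alkylate at the sulfonyl carbon, so the E olefin stays where it is.

Step 25
Reactants: 31 acyclic diyne C10 sulfone
Product: 32 C16 allylic alcohol (sulfone kept)
Conditions: (NH4)2Ce(NO3)6, NaHCO3, MeCN/H2O, 0 °C
Reagents that add atoms: none
Why: Oxidative dearylation of the PMP ether to benzoquinone by the tetravalent cerium salt; it is placed before step 26 because zerovalent palladium and hydride would cleave an allyl aryl ether.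

Step 26
Reactants: 32 C16 allylic alcohol
Product: 33 acyclic diyne allylic alcohol (no sulfone)
Conditions: PdCl2(dppp) (cat.), LiBHEt3, THF, −20 to 0 °C
Reagents that add atoms: none
Why: Palladium-catalysed reductive desulfonylation: the π-allyl complex formed by ionisation of the allylic sulfone takes hydride at C10, its less substituted terminus, which should keep the C8=C9 bond in place and E, while the C16 hydroxyl sits as its lithium alkoxide and is not ionised.

Step 27
Reactants: 33 acyclic diyne allylic alcohol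
Product: 34 enal (C16 CHO)
Conditions: MnO2, CH2Cl2, 20 °C
Reagents that add atoms: none
Why: MnO2 oxidises only the allylic primary alcohol and is inert toward alkynes, oxirane and silyl ether.

Step 28
Reactants: 34 enal
Product: 35 acrylic acid
Conditions: NaClO2, NaH2PO4, 2-methylbut-2-ene, t-BuOH/H2O, 0 °C
Reagents that add atoms: sodium chlorite, [Na+].[O-]Cl=O
Why: Pinnick oxidation of the 2-substituted acrolein; the excess scavenger alkene takes up HOCl and so protects the C8=C9 olefin.

Step 29
Reactants: 35 acrylic acid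
Product: 36 acyclic diyne methyl ester (metathesis precursor)
Conditions: Me3SiCHN2, PhMe/MeOH, 0 °C
Reagents that add atoms: (trimethylsilyl)diazomethane, C[Si](C)(C)C=[N+]=[N-]
Why: O-methylation of the carboxylic acid by the diazoalkane under neutral conditions, so the acrylate appears only after all carbanion and hydride steps.

Step 30
Reactants: 36 acyclic diyne methyl ester
Product: 37 14-membered cycloalkyne TES ether
Conditions: Mo(≡CC6H4OMe-4)(OSiPh3)3 (15 mol %), 5 Å MS, PhMe (2 mM), 20 to 60 °C
Reagents that add atoms: none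
Why: The alkylidyne undergoes [2+2] cycloaddition with the less hindered C7 prop-1-ynyl group, the molybdacyclobutadiene opens to give a substrate-bound alkylidyne, and a second cycloaddition and cycloreversion with the C4 prop-1-ynyl group closes the ring and expels but-2-yne, which the 5 Å sieves adsorb so that the equilibrium is drawn to 37. The closest known reaction type is ring-closing alkyne metathesis to 12- to 18-membered cycloalkynes with molybdenum alkylidyne triphenylsilanolate catalysts. The one ring is closed as a 14-membered macrocycle with the new C5≡C6 bond inside the ring, and high dilution should suppress dimers. No stereocentre is formed, and C1, C4, C12 and C13 are not involved. The step needs chemoselectivity for the two alkynes over the C8=C9 olefin, the acrylate, the oxirane and the ester, which the alkylidyne provides because it does not engage C=C bonds, while the TES cap keeps the C4 oxygen from exchanging with the silanolate ligands.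

Step 31
Reactants: 37 14-membered cycloalkyne TES ether
Product: 38 cycloalkynol
Conditions: Bu4NF, AcOH, THF, 0 to 20 °C
Reagents that add atoms: none
Why: Fluoride-driven desilylation buffered by acetic acid frees the C4 hydroxyl without basic conditions that could harm the acrylate or the oxirane.

Step 32
Reactants: 38 cycloalkynol
Product: 39 C5 alkenylstannane
Conditions: [Cp*RuCl]4 (cat.), Bu3SnH (slow addition), CH2Cl2, 20 °C
Reagents that add atoms: tributyltin hydride, CCCC[SnH](CCCC)CCCC
Why: Hydroxyl-directed trans-hydrostannation: a hydrogen bond from the C4 hydroxyl to the chloride ligand on ruthenium places tin on the proximal C5 and hydrogen on C6 on opposite sides of the former triple bond, and the catalyst should not add to the C=C bonds.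

Step 33
Reactants: 39 C5 alkenylstannane
Product: 41 target hydroxy ketone, via enol trifluoroacetate 40 (not isolated)
Conditions: Cu(OCOCF3)2·xH2O, 4-(dimethylamino)pyridine, DMSO, 45 °C; aq. NaHCO3
Reagents that add atoms: copper bis(trifluoroacetate), [Cu+2].[O-]C(=O)C(F)(F)F.[O-]C(=O)C(F)(F)F
Why: Chan–Lam-type oxidation of the C–Sn bond: tin–copper exchange helped by the neighbouring hydroxyl, oxidation to an alkenyl trivalent copper species and C–O reductive elimination give the C5 enol trifluoroacetate, which is hydrolysed on work-up to the C5 ketone with C1, C4, C12 and C13 untouched.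

Compound list
1 | (R)-carvone, (5R)-2-methyl-5-(prop-1-en-2-yl)cyclohex-2-en-1-one | CC1=CC[C@H](CC1=O)C(C)=C | starting material
2 | trans-carvone oxide, (1R,4R,6R)-1-methyl-4-(prop-1-en-2-yl)-7-oxabicyclo[4.1.0]heptan-2-one | CC(=C)[C@@H]1C[C@H]2O[C@@]2(C)C(=O)C1 | intermediate
3 | (1R,4R,6R)-4-(3-chloroprop-1-en-2-yl)-1-methyl-7-oxabicyclo[4.1.0]heptan-2-one | ClCC(=C)[C@@H]1C[C@H]2O[C@@]2(C)C(=O)C1 | intermediate
4 | (1R,4R,6R)-4-[3-(4-methoxyphenoxy)prop-1-en-2-yl]-1-methyl-7-oxabicyclo[4.1.0]heptan-2-one | COc1ccc(OCC(=C)[C@@H]2C[C@H]3O[C@@]3(C)C(=O)C2)cc1 | intermediate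
5 | 3-hydroxy derivative of 4 (OH on the ketone α-carbon, epimers there; other centres as in 4) | COc1ccc(OCC(=C)[C@@H]2C[C@H]3O[C@@]3(C)C(=O)C2O)cc1 | intermediate
6 | seco aldehyde ester: C2 CHO, C11 CO2Me, C16 O-PMP, 12,13-oxirane | O=C[C@H](C(=C)COc1ccc(OC)cc1)C[C@H]1O[C@@]1(C)C(=O)OC | intermediate
7 | seco hydroxy ester: C2 CH2OH, C11 CO2Me | OC[C@H](C(=C)COc1ccc(OC)cc1)C[C@H]1O[C@@]1(C)C(=O)OC | intermediate
8 | C2 iodide, C11 CO2Me | IC[C@H](C(=C)COc1ccc(OC)cc1)C[C@H]1O[C@@]1(C)C(=O)OC | intermediate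
9 | C2 phenyl sulfone, C11 CO2Me | O=S(=O)(C[C@H](C(=C)COc1ccc(OC)cc1)C[C@H]1O[C@@]1(C)C(=O)OC)c1ccccc1 | intermediate
10 | C2 phenyl sulfone, C11 CH2OH | O=S(=O)(C[C@H](C(=C)COc1ccc(OC)cc1)C[C@H]1O[C@@]1(C)CO)c1ccccc1 | intermediate
11 | C2 phenyl sulfone, C11 CH2OTES | O=S(=O)(C[C@H](C(=C)COc1ccc(OC)cc1)C[C@H]1O[C@@]1(C)CO[Si](CC)(CC)CC)c1ccccc1 | intermediate
12 | (R)-2-methylglycidol, [(2R)-2-methyloxiran-2-yl]methanol | C[C@@]1(CO)CO1 | starting material
13 | (2S)-2-{[(4-methoxybenzyl)oxy]methyl}-2-methyloxirane | C[C@@]1(COCc2ccc(OC)cc2)CO1 | intermediate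
14 | coupled hydroxy sulfone: C5 O-PMB, C4 tertiary OH, C2 SO2Ph (epimers), C11 OTES, C16 O-PMP | COc1ccc(COC[C@@](C)(O)CC([C@H](C(=C)COc2ccc(OC)cc2)C[C@H]2O[C@@]2(C)CO[Si](CC)(CC)CC)S(=O)(=O)c2ccccc2)cc1 | intermediate
15 | as 14 with C2 = CH2 | COc1ccc(COC[C@@](C)(O)CC[C@H](C(=C)COc2ccc(OC)cc2)C[C@H]2O[C@@]2(C)CO[Si](CC)(CC)CC)cc1 | intermediate
16 | C4 and C11 bis-TES ether of 15 | COc1ccc(COC[C@@](C)(O[Si](CC)(CC)CC)CC[C@H](C(=C)COc2ccc(OC)cc2)C[C@H]2O[C@@]2(C)CO[Si](CC)(CC)CC)cc1 | intermediate
17 | C5 primary alcohol | OC[C@@](C)(O[Si](CC)(CC)CC)CC[C@H](C(=C)COc1ccc(OC)cc1)C[C@H]1O[C@@]1(C)CO[Si](CC)(CC)CC | intermediate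
18 | C5 aldehyde | O=C[C@@](C)(O[Si](CC)(CC)CC)CC[C@H](C(=C)COc1ccc(OC)cc1)C[C@H]1O[C@@]1(C)CO[Si](CC)(CC)CC | intermediate
19 | 1,1-dibromoalkene at C5 | BrC(Br)=C[C@@](C)(O[Si](CC)(CC)CC)CC[C@H](C(=C)COc1ccc(OC)cc1)C[C@H]1O[C@@]1(C)CO[Si](CC)(CC)CC | intermediate
20 | lithium acetylide at C5≡C | [Li]C#C[C@@](C)(O[Si](CC)(CC)CC)CC[C@H](C(=C)COc1ccc(OC)cc1)C[C@H]1O[C@@]1(C)CO[Si](CC)(CC)CC | intermediate
21 | C4 prop-1-ynyl compound (C4 OTES, C11 OTES, C16 O-PMP) | CC#C[C@@](C)(O[Si](CC)(CC)CC)CC[C@H](C(=C)COc1ccc(OC)cc1)C[C@H]1O[C@@]1(C)CO[Si](CC)(CC)CC | intermediate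
22 | C11 alcohol of 21 | CC#C[C@@](C)(O[Si](CC)(CC)CC)CC[C@H](C(=C)COc1ccc(OC)cc1)C[C@H]1O[C@@]1(C)CO | intermediate
23 | prenyl acetate, 3-methylbut-2-en-1-yl acetate | CC(C)=CCOC(C)=O | starting material
24 | (2E)-4-hydroxy-3-methylbut-2-en-1-yl acetate | CC(=O)OC/C=C(C)/CO | intermediate
25 | (2E)-4-bromo-3-methylbut-2-en-1-yl acetate | CC(=O)OC/C=C(C)/CBr | intermediate
26 | (2E)-3-methylhept-2-en-5-yn-1-yl acetate | CC(=O)OC/C=C(C)/CC#CC | intermediate
27 | (2E)-3-methylhept-2-en-5-yn-1-ol | OC/C=C(C)/CC#CC | intermediate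
28 | (2E)-1-bromo-3-methylhept-2-en-5-yne | BrC/C=C(C)/CC#CC | intermediate
29 | {[(2E)-3-methylhept-2-en-5-yn-1-yl]sulfonyl}benzene | O=S(=O)(C/C=C(C)/CC#CC)c1ccccc1 | intermediate
30 | C11 triflate of 22 | CC#C[C@@](C)(O[Si](CC)(CC)CC)CC[C@H](C(=C)COc1ccc(OC)cc1)C[C@H]1O[C@@]1(C)COS(=O)(=O)C(F)(F)F | intermediate
31 | acyclic diyne with C10 SO2Ph (epimers), C16 O-PMP, C4 OTES | CC#C[C@@](C)(O[Si](CC)(CC)CC)CC[C@H](C(=C)COc1ccc(OC)cc1)C[C@H]1O[C@@]1(C)CC(/C=C(C)/CC#CC)S(=O)(=O)c1ccccc1 | intermediate
32 | as 31 with free C16 OH | CC#C[C@@](C)(O[Si](CC)(CC)CC)CC[C@H](C(=C)CO)C[C@H]1O[C@@]1(C)CC(/C=C(C)/CC#CC)S(=O)(=O)c1ccccc1 | intermediate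
33 | acyclic diyne allylic alcohol (C16 CH2OH, C10 = CH2) | CC#C[C@@](C)(O[Si](CC)(CC)CC)CC[C@H](C(=C)CO)C[C@H]1O[C@@]1(C)CC/C=C(C)/CC#CC | intermediate
34 | acyclic diyne enal (C16 CHO) | CC#C[C@@](C)(O[Si](CC)(CC)CC)CC[C@H](C(=C)C=O)C[C@H]1O[C@@]1(C)CC/C=C(C)/CC#CC | intermediate
35 | acyclic diyne acrylic acid | CC#C[C@@](C)(O[Si](CC)(CC)CC)CC[C@H](C(=C)C(=O)O)C[C@H]1O[C@@]1(C)CC/C=C(C)/CC#CC | intermediate
36 | acyclic diyne methyl ester, prop-1-ynyl groups on C4 and C7 | CC#C[C@@](C)(O[Si](CC)(CC)CC)CC[C@H](C(=C)C(=O)OC)C[C@H]1O[C@@]1(C)CC/C=C(C)/CC#CC | intermediate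
37 | 14-membered C5≡C6 cycloalkyne, C4 OTES | C=C(C(=O)OC)[C@H]1CC[C@](C)(O[Si](CC)(CC)CC)C#CC/C(C)=C/CC[C@]2(C)O[C@@H]2C1 | intermediate
38 | 14-membered cycloalkynol (C4 OH) | C=C(C(=O)OC)[C@H]1CC[C@](C)(O)C#CC/C(C)=C/CC[C@]2(C)O[C@@H]2C1 | intermediate
39 | C5 tributylstannyl alkene (H on C6 trans to tin; C4 and C7 trans) | C=C(C(=O)OC)[C@H]1CC[C@](C)(O)/C([Sn](CCCC)(CCCC)CCCC)=C/C/C(C)=C/CC[C@]2(C)O[C@@H]2C1 | intermediate
40 | C5 enol trifluoroacetate | C=C(C(=O)OC)[C@H]1CC[C@](C)(O)/C(OC(=O)C(F)(F)F)=C/C/C(C)=C/CC[C@]2(C)O[C@@H]2C1 | intermediate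
41 | CNP0154954.4, C4 hydroxy C5 ketone with 12,13-oxirane and C1 acrylate | C=C(C(=O)OC)[C@H]1CC[C@](C)(O)C(=O)CC/C(C)=C/CC[C@]2(C)O[C@@H]2C1 | target

Total step count: 33. Longest linear sequence: 27 steps from (R)-carvone (steps 1–9, 11–18, 24–33).

Steps most likely to fail

Step 30. The alkylidyne may fail to engage the alkyne next to the fully substituted, silyloxy-bearing C4, so that only the C7 alkyne reacts and open-chain oligomers form. The fallback closes the ring at C10–C11 by intramolecular alkylation of an allyl sulfone anion, after the C6–C7 bond has been made between the two halves. It sets out from dibromoalkene 19: n-BuLi gives acetylide 20, which after transmetallation with CuBr·SMe2 is alkylated by bromide 25 to the enyne acetate F1. K2CO3/MeOH gives the allylic alcohol F2, CBr4/PPh3 the bromide F3, PhSO2Na the allyl sulfone F4, PPTS/MeOH the C11 alcohol F5, and Tf2O/2,6-lutidine the triflate F6. Slow addition of F6 to LiN(SiMe3)2 in THF at high dilution should close the 14-membered ring to the macrocyclic sulfone F7. (NH4)2Ce(NO3)6 then frees the C16 alcohol F8, PdCl2(dppp)/LiBHEt3 removes the sulfone to give the cycloalkyne alcohol F9, and MnO2, NaClO2 and Me3SiCHN2 lead through the enal F10 and the acid F11 to cycloalkyne 37, where the route resumes.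

Step 33. Tin–copper exchange at the hindered C5 beside the tertiary carbinol may be slow, so that protodestannation to the plain alkene outruns C–O bond formation. The fallback sets out from cycloalkynol 38 and uses no tin: silver-catalysed carboxylative cyclisation (AgOAc, DBU, CO2, PhMe, 20 °C) should give, by anti 5-exo-dig attack of the carbonate oxygen on C5, the (Z)-alkylidene cyclic carbonate F12. LiOH in THF/H2O at 0 °C opens the carbonate, the enolate tautomerises to the C5 ketone and the hemicarbonate on C4 loses CO2, which gives the target 41.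

Step 11. BF3 may trigger rearrangement of the C12–C13 oxirane, or the C2 carbanion may open it intramolecularly, before the intermolecular opening of 13 is complete. The fallback reverses the polarity and needs no Lewis acid. Sodium benzenesulfinate opens 13 at its CH2 carbon (H2O/EtOH, 80 °C) to the β-hydroxy sulfone F13. Iodide 8 is reduced with i-Bu2AlH to the iodo alcohol F14 and silylated (Et3SiCl, imidazole) to the iodo TES ether F15. The dilithio derivative of F13 (2 n-BuLi, THF/DMPU, −78 to 0 °C) is C-alkylated by F15 to the C3 sulfone F16, and Na(Hg) desulfonylation of F16 gives 15, where the route resumes.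

Further compounds
F1 | step 30 | enyne acetate (C6–C7 joined; C10 OAc, C4 OTES, C11 OTES, C16 O-PMP) | CC(=O)OC/C=C(C)/CC#C[C@@](C)(O[Si](CC)(CC)CC)CC[C@H](C(=C)COc1ccc(OC)cc1)C[C@H]1O[C@@]1(C)CO[Si](CC)(CC)CC
F2 | step 30 | C10 allylic alcohol | OC/C=C(C)/CC#C[C@@](C)(O[Si](CC)(CC)CC)CC[C@H](C(=C)COc1ccc(OC)cc1)C[C@H]1O[C@@]1(C)CO[Si](CC)(CC)CC
F3 | step 30 | C10 allylic bromide | BrC/C=C(C)/CC#C[C@@](C)(O[Si](CC)(CC)CC)CC[C@H](C(=C)COc1ccc(OC)cc1)C[C@H]1O[C@@]1(C)CO[Si](CC)(CC)CC
F4 | step 30 | C10 allyl phenyl sulfone | O=S(=O)(C/C=C(C)/CC#C[C@@](C)(O[Si](CC)(CC)CC)CC[C@H](C(=C)COc1ccc(OC)cc1)C[C@H]1O[C@@]1(C)CO[Si](CC)(CC)CC)c1ccccc1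
F5 | step 30 | C11 alcohol of F4 | O=S(=O)(C/C=C(C)/CC#C[C@@](C)(O[Si](CC)(CC)CC)CC[C@H](C(=C)COc1ccc(OC)cc1)C[C@H]1O[C@@]1(C)CO)c1ccccc1
F6 | step 30 | C11 triflate of F5 | O=S(=O)(C/C=C(C)/CC#C[C@@](C)(O[Si](CC)(CC)CC)CC[C@H](C(=C)COc1ccc(OC)cc1)C[C@H]1O[C@@]1(C)COS(=O)(=O)C(F)(F)F)c1ccccc1
F7 | step 30 | 14-membered cycloalkyne with C10 SO2Ph (epimers), C16 O-PMP, C4 OTES | C=C(COc3ccc(OC)cc3)[C@H]1CC[C@](C)(O[Si](CC)(CC)CC)C#CC/C(C)=C/C(S(=O)(=O)c3ccccc3)C[C@]2(C)O[C@@H]2C1
F8 | step 30 | as F7 with free C16 OH | C=C(CO)[C@H]1CC[C@](C)(O[Si](CC)(CC)CC)C#CC/C(C)=C/C(S(=O)(=O)c3ccccc3)C[C@]2(C)O[C@@H]2C1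
F9 | step 30 | cycloalkyne allylic alcohol (C10 = CH2) | C=C(CO)[C@H]1CC[C@](C)(O[Si](CC)(CC)CC)C#CC/C(C)=C/CC[C@]2(C)O[C@@H]2C1
F10 | step 30 | cycloalkyne enal | C=C(C=O)[C@H]1CC[C@](C)(O[Si](CC)(CC)CC)C#CC/C(C)=C/CC[C@]2(C)O[C@@H]2C1
F11 | step 30 | cycloalkyne acrylic acid | C=C(C(=O)O)[C@H]1CC[C@](C)(O[Si](CC)(CC)CC)C#CC/C(C)=C/CC[C@]2(C)O[C@@H]2C1
F12 | step 33 | (Z)-alkylidene cyclic carbonate spanning C4–O and C5–O | C=C(C(=O)OC)[C@H]1CC[C@]3(C)OC(=O)O/C3=C\C/C(C)=C/CC[C@]2(C)O[C@@H]2C1
F13 | step 11 | β-hydroxy sulfone from 13: 1-[(4-methoxybenzyl)oxy]-2-methyl-3-(phenylsulfonyl)propan-2-ol, C4 centre as in 13 | COc1ccc(COC[C@@](C)(O)CS(=O)(=O)c2ccccc2)cc1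
F14 | step 11 | C2 iodide with C11 CH2OH | IC[C@H](C(=C)COc1ccc(OC)cc1)C[C@H]1O[C@@]1(C)CO
F15 | step 11 | C2 iodide with C11 CH2OTES | IC[C@H](C(=C)COc1ccc(OC)cc1)C[C@H]1O[C@@]1(C)CO[Si](CC)(CC)CC
F16 | step 11 | C3 sulfone isomer of 14 (C3 epimers) | COc1ccc(COC[C@@](C)(O)C(C[C@H](C(=C)COc2ccc(OC)cc2)C[C@H]2O[C@@]2(C)CO[Si](CC)(CC)CC)S(=O)(=O)c2ccccc2)cc1
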